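The numbers are assumed; the rest is arithmetic.

Over the 80 min of this run the solid dissolves slowly while the catalyst draws the solution down, so I first asked at what level the dissolved starting material must settle.

    free catalyst + by-product → spent catalyst (k1 = 0.443 L mol⁻¹ min⁻¹)
    solid substrate ⇌ starting material, rate k2*(cs2 - [starting material]) while solid is left; crystals form when [starting material] > cs2 (cs2 = 4.3 mM, k2 = 0.0550 min⁻¹)
    catalyst intermediate C → free catalyst + target (k3 = 1.20 min⁻¹)
    2 starting material → homo dimer (k4 = 1.44 L mol⁻¹ min⁻¹)
    catalyst intermediate B → by-product + catalyst intermediate C (k5 = 1.61 min⁻¹)
    partner + catalyst intermediate A ⇌ catalyst intermediate B (K6 = 89.1 L mol⁻¹, k6 = 1450 L mol⁻¹ min⁻¹)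
    starting material + free catalyst → catalyst intermediate A (k7 = 50.2 L mol⁻¹ min⁻¹)

solid substrate 20 mM; partner 14.0 mM; free catalyst 1.0 mM; time 80 min

- a species is counted by the solid substrate in it: one homo dimer counts as two
- two of one species on the left: rate k times its square, two consumed each time
- given per volume of solution although it is solid: solid substrate
- at the start none of the solid substrate is in solution
- starting material means what is dissolved; the solid is not counted in it
- run time (flask): 80 min

* the target standing at 80 min, as a percentage of the solid substrate charged
* concentration of starting material in solution at 80 min, in percent of saturation

**Two extremes.** If the catalyst took up starting material instantly, the solution would stay empty and dissolution would deliver 94.6% of the charge by 80 min. Even then, partner, the limiting reagent at 14.0 mM against 20 mM of solid substrate, allows 70.0% of target. With no capture, [starting material] would stay below saturation at 4.3 mM, because homo dimer formation would still drain the solution while dissolution went on.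

**Balance fraction.** While [free catalyst] stood near its charge, capture was pseudo-first-order with constant 0.0502 min⁻¹. This is close to the dissolution coefficient 0.0550 min⁻¹, so the flask had to lie between the extremes. I set dissolution equal to capture. The balance fraction, the part of saturation at which they match, is the dissolution coefficient divided by the sum of itself and the capture constant, and it came to 52.3%.

**Reckoned yield.** The solution approaches that level with a time constant of 9.51 min. Catalyst intermediates B and C have half-lives of 0.43 min and 0.58 min, far shorter than that, so I let captured material pass straight on to target. A feed of 0.113 mM min⁻¹ running after that lag gave 39.8% of the charge as target.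

**The forecast.** The forecast gave 27% of target and 57% of saturation, starting from “Dissolution and catalytic consumption should balance”; its target stood below mine and its saturation above mine.

**The result.** The flask gave 31.4% of target and 55.7% of saturation. Target fell 8.4 percentage points short of my figure, and homo dimer held 5.14% of the charge at 80.0 min. Free catalyst then stood at 71.3% of its charge, which raises the balance fraction to 60.6%, so the reading lay between that and 52.3%. The neighbour flask, read at 2.5 h, held 47.4% of its free catalyst, 16.1% of the charge still solid and 11.5% as homo dimer. There the balance fraction is 69.8%, or 15.0% of the charge, and the neighbour flask held 13.3% as starting material.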